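The route rests on making the ring-fusion bond C5–C10 of the decalin (drimane labels: C10 quaternary CMe, C5 ring-fusion CH, C4 CMe2, C8=C9 ring alkene) in an auxiliary-controlled intramolecular Diels–Alder reaction of an open-chain triene. The target's C8=C9 alkene beside quaternary C10 allows C7–C10 of ring B to be a 2-silyloxy diene (C9 as enol carbon) and C5=C6 an N-enoyl oxazolidinone dienophile; the C1–C4 tether becomes ring A. One operation forms C5–C10 and C6–C7, both rings and both stereocentres, and leaves a C9 ketone whose enol triflate takes the complete side chain by Negishi coupling.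

Key step: step 7

Remark: labels C1–C10 in the text are drimane labels (locants inside names are IUPAC); the C8 stereocentre of 16–18 is carried as an epimer mixture because step 10 erases it, and compounds 1, 2, 5, 10, 11, 21 and 27 are assumed to be commercial.

Step 1
Reactants: 1 isobutyronitrile; 2 1,3-diiodopropane
Product: 4 5-iodo-2,2-dimethylpentanenitrile, via lithiated isobutyronitrile 3 (not isolated)
Conditions: LiN(iPr)2, THF, −78 °C; then added to 2 (3 equiv), THF, −78 °C to rt
Reagents that add atoms: none
Why: SN2 alkylation of the nitrile-stabilised tertiary carbanion with an excess of the symmetrical diiodide should stop at mono-alkylation, because the quaternary product cannot be deprotonated again.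

Step 2
Reactants: 5 2-methylpent-1-en-3-one; 4 5-iodo-2,2-dimethylpentanenitrile
Product: 7 rac-2,2,6,8-tetramethyl-7-oxonon-8-enenitrile, via lithium dienolate 6 (not isolated)
Conditions: LiN(iPr)2, THF, −78 °C; then 4, DMPU, −78 to −20 °C
Reagents that add atoms: none
Why: Kinetic deprotonation of the enone at its only α' position gives the cross-conjugated lithium dienolate, which is C-alkylated by the primary iodide (enolate alkylation), and the new stereocentre is racemic and is erased in step 3.

Step 3
Reactants: 7 rac-2,2,6,8-tetramethyl-7-oxonon-8-enenitrile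
Product: 8 7-{[tert-butyl(dimethyl)silyl]oxy}-2,2,6,8-tetramethylnona-6,8-dienenitrile (6E/6Z mixture)
Conditions: TBSOTf, Et3N, CH2Cl2, 0 °C to rt
Reagents that add atoms: tert-butyldimethylsilyl trifluoromethanesulfonate, CC(C)(C)[Si](C)(C)OS(=O)(=O)C(F)(F)F
Why: Soft enolisation and O-silylation toward the only enolisable carbon (silyl enol ether formation) gives the 2-silyloxy diene, which also masks the ketone against the hydride of step 4.

Step 4
Reactants: 8 7-{[tert-butyl(dimethyl)silyl]oxy}-2,2,6,8-tetramethylnona-6,8-dienenitrile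
Product: 9 7-{[tert-butyl(dimethyl)silyl]oxy}-2,2,6,8-tetramethylnona-6,8-dienal
Conditions: iBu2AlH, toluene, −78 to −40 °C; then aqueous sodium potassium tartrate, pH 7 buffer
Reagents that add atoms: water, O
Why: Reduction of the hindered nitrile with iBu2AlH stops at the N-aluminio imine, which hydrolyses to the aldehyde on buffered work-up (nitrile half-reduction), while the silyl enol ether is inert to the hydride.

Step 5
Reactants: 10 (S)-4-benzyl-1,3-oxazolidin-2-one; 11 2-(diethoxyphosphoryl)acetic acid
Product: 13 (S)-4-benzyl-3-[2-(diethoxyphosphoryl)acetyl]-1,3-oxazolidin-2-one, via mixed pivalic anhydride 12 (not isolated)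
Conditions: tBuCOCl, Et3N, THF, −20 °C; then 10, LiCl, rt
Reagents that add atoms: none
Why: N-Acylation of the oxazolidinone by the mixed anhydride under LiCl/Et3N activation gives the phosphonate imide without touching the auxiliary stereocentre.

Step 6
Reactants: 9 7-{[tert-butyl(dimethyl)silyl]oxy}-2,2,6,8-tetramethylnona-6,8-dienal; 13 (S)-4-benzyl-3-[2-(diethoxyphosphoryl)acetyl]-1,3-oxazolidin-2-one
Product: 14 (S)-4-benzyl-3-[(2E)-9-{[tert-butyl(dimethyl)silyl]oxy}-4,4,8,10-tetramethylundeca-2,8,10-trienoyl]-1,3-oxazolidin-2-one (8E/8Z mixture)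
Conditions: LiCl, iPr2NEt, MeCN, rt
Reagents that add atoms: none
Why: The Horner–Wadsworth–Emmons olefination of the non-enolisable α-quaternary aldehyde with the stabilised phosphonate under mild LiCl/amine conditions should give the E-enoyl imide and leave the silyl enol ether intact.

Step 7
Reactants: 14 (S)-4-benzyl-3-[(2E)-9-{[tert-butyl(dimethyl)silyl]oxy}-4,4,8,10-tetramethylundeca-2,8,10-trienoyl]-1,3-oxazolidin-2-one
Product: 16 (S)-4-benzyl-3-{[(1S,4aS,8aS)-3,4a,8,8-tetramethyl-4-oxodecahydronaphthalen-1-yl]carbonyl}-1,3-oxazolidin-2-one (C3 epimers), via silyl enol ether cycloadduct 15 (not isolated)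
Conditions: Me2AlCl (1.5 equiv), CH2Cl2, −78 to −20 °C; then 1 M HCl, THF, rt
Reagents that add atoms: none
Why: Me2AlCl binds both imide carbonyls as a cationic aluminium chelate with an s-cis enoyl unit, and the tethered 2-silyloxy diene (C7=C8–C9=C10) adds across C5=C6 in a type 1 intramolecular Diels–Alder reaction that is expected to be strongly asynchronous, the enol ether carbon C10 bonding to the β-carbon C5 first (Mukaiyama–Michael character) before C6 closes onto C7. The closest known reaction type is the Me2AlCl-promoted intramolecular Diels–Alder reaction of trienoyl oxazolidinones, which gives trans-fused bicycles through the endo transition state. Ring A closes through the C5–C10 bond in the 6-exo sense over the chair-like C1–C4 tether, and ring B closes as the new cyclohexene through C6–C7 (6-endo in stepwise terms), leaving C8=C9 as a silyl enol ether that the acidic work-up hydrolyses to the C9 ketone. C5 is controlled by the auxiliary, whose benzyl group shields one face of the chelated dienophile so that C10 adds to the opposite face (5S from the S auxiliary); C10 is controlled by the endo, chair-like transition state in which the C9 enol unit (A(1,3) strain with C1) and C6 both sit pseudo-equatorial on the forming ring A, which gives the trans fusion (10S); C6 follows from suprafacial addition to the E-alkene and is removed in step 9. The step needs regioselectivity, trans over cis fusion and π-face selectivity, which are secured respectively by the tether together with the matched polarity of enol ether carbon and enoyl β-carbon, by the Lewis-acid-enforced endo preference, and by the chelated auxiliary. Both enol ether isomers of 14 should converge on 16 if the second bond forms after the first.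

Step 8
Reactants: 16 (S)-4-benzyl-3-{[(1S,4aS,8aS)-3,4a,8,8-tetramethyl-4-oxodecahydronaphthalen-1-yl]carbonyl}-1,3-oxazolidin-2-one
Product: 17 (1S,4aS,8aS)-3,4a,8,8-tetramethyl-4-oxodecahydronaphthalene-1-carboxylic acid (C3 epimers)
Conditions: LiOH, H2O2, THF/H2O, 0 °C; then Na2SO3; then 1 M HCl
Reagents that add atoms: hydrogen peroxide, OO
Why: Hydroperoxide attacks the exocyclic imide carbonyl selectively (hydrolytic auxiliary cleavage), which releases the acid and the recoverable auxiliary 10 without affecting C5 or C10.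

Step 9
Reactants: 17 (1S,4aS,8aS)-3,4a,8,8-tetramethyl-4-oxodecahydronaphthalene-1-carboxylic acid
Product: 18 (4aS,8aS)-2,5,5,8a-tetramethyloctahydronaphthalen-1(2H)-one (C2 epimers)
Conditions: 9-mesityl-10-methylacridinium tetrafluoroborate (5 mol%), PhSSPh (10 mol%), iPr2NEt (20 mol%), CF3CH2OH, blue LED, rt
Reagents that add atoms: none
Why: Photoredox hydrodecarboxylation (single-electron oxidation of the carboxylate, loss of CO2 and hydrogen-atom transfer from thiophenol to the secondary C6 radical) removes the activating carbon and leaves C6 as CH2, so no stereocentre is at stake.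

Step 10
Reactants: 18 (4aS,8aS)-2,5,5,8a-tetramethyloctahydronaphthalen-1(2H)-one
Product: 20 (4aS,8aS)-2,5,5,8a-tetramethyl-3,4,4a,5,6,7,8,8a-octahydronaphthalen-1-yl trifluoromethanesulfonate, via potassium enolate 19 (not isolated)
Conditions: KN(SiMe3)2, THF, −78 to 0 °C; then PhNTf2, −78 °C to rt
Reagents that add atoms: N-phenylbis(trifluoromethanesulfonimide), O=S(=O)(N(c1ccccc1)S(=O)(=O)C(F)(F)F)C(F)(F)F
Why: Because C10 is quaternary the ketone can enolise only toward C8, so O-triflation of the potassium enolate (enol triflate formation) fixes the tetrasubstituted C8=C9 alkene regiospecifically and erases the C8 stereocentre.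

Step 11
Reactants: 21 methyl (S)-3-hydroxy-2-methylpropanoate
Product: 22 methyl (S)-3-{[tert-butyl(dimethyl)silyl]oxy}-2-methylpropanoate
Conditions: TBSCl, imidazole, DMF, rt
Reagents that add atoms: tert-butyldimethylsilyl chloride, CC(C)(C)[Si](C)(C)Cl
Why: Silylation of the primary alcohol (silyl ether protection) leaves the stereocentre untouched.

Step 12
Reactants: 22 methyl (S)-3-{[tert-butyl(dimethyl)silyl]oxy}-2-methylpropanoate
Product: 23 (S)-3-{[tert-butyl(dimethyl)silyl]oxy}-2-methylpropanal
Conditions: iBu2AlH, CH2Cl2, −78 °C; then aqueous sodium potassium tartrate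
Reagents that add atoms: none
Why: Low-temperature half-reduction of the ester with iBu2AlH through the stable tetrahedral aluminium hemiacetal gives the aldehyde, which is used at once to avoid epimerisation of the α-stereocentre.

Step 13
Reactants: 23 (S)-3-{[tert-butyl(dimethyl)silyl]oxy}-2-methylpropanal
Product: 24 tert-butyl{[(2R,3E)-4-iodo-2-methylbut-3-en-1-yl]oxy}dimethylsilane
Conditions: CHI3, CrCl2, THF/dioxane, 0 °C to rt
Reagents that add atoms: iodoform, IC(I)I
Why: The Takai olefination (geminal dichromium reagent from iodoform and divalent chromium) converts the aldehyde into the E-vinyl iodide under non-basic conditions that preserve the adjacent stereocentre, whose descriptor changes to R only through the priority change.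

Step 14
Reactants: 24 tert-butyl{[(2R,3E)-4-iodo-2-methylbut-3-en-1-yl]oxy}dimethylsilane
Product: 25 (2R,3E)-4-iodo-2-methylbut-3-enoic acid
Conditions: CrO3, H2SO4, H2O, acetone, 0 °C
Reagents that add atoms: water, O
Why: Jones oxidation cleaves the primary silyl ether in the acidic medium and oxidises the liberated alcohol through the aldehyde hydrate to the acid, and the acidic conditions should neither epimerise nor conjugate the β,γ-unsaturated acid.

Step 15
Reactants: 25 (2R,3E)-4-iodo-2-methylbut-3-enoic acid
Product: 26 methyl (2R,3E)-4-iodo-2-methylbut-3-enoate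
Conditions: Me3SiCHN2, MeOH/toluene, 0 °C
Reagents that add atoms: (trimethylsilyl)diazomethane, C[Si](C)(C)C=[N+]=[N-]
Why: O-Methylation of the acid with the diazo reagent (esterification) is neutral, so the configurationally sensitive allylic α-stereocentre is retained.

Step 16
Reactants: 27 but-3-yn-1-ol; 26 methyl (2R,3E)-4-iodo-2-methylbut-3-enoate
Product: 29 methyl (2R,3E,5E)-8-hydroxy-2,6-dimethylocta-3,5-dienoate, via alkenylalane 28 (not isolated)
Conditions: Me3Al (3 equiv), Cp2ZrCl2 (25 mol%), CH2Cl2, 0 °C to rt; then 26, ZnCl2, Pd(PPh3)4 (5 mol%), THF, rt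
Reagents that add atoms: trimethylaluminium, C[Al](C)C
Why: Zirconium-catalysed syn-carboalumination of the alkyne sets the E-trisubstituted alkene and the alkenyl metal couples with the vinyl iodide with retention at both partners (Negishi carboalumination and cross-coupling), which gives the E,E-diene under non-basic conditions that spare the ester stereocentre.

Step 17
Reactants: 29 methyl (2R,3E,5E)-8-hydroxy-2,6-dimethylocta-3,5-dienoate
Product: 30 methyl (2R,3E,5E)-8-iodo-2,6-dimethylocta-3,5-dienoate
Conditions: I2, PPh3, imidazole, CH2Cl2, 0 °C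
Reagents that add atoms: iodine, II
Why: Appel-type iodination of the primary alcohol proceeds by SN2 displacement of the oxyphosphonium ion and involves neither the diene nor the stereocentre.

Step 18
Reactants: 30 methyl (2R,3E,5E)-8-iodo-2,6-dimethylocta-3,5-dienoate; 20 (4aS,8aS)-2,5,5,8a-tetramethyl-3,4,4a,5,6,7,8,8a-octahydronaphthalen-1-yl trifluoromethanesulfonate
Product: 32 methyl (2R,3E,5E)-2,6-dimethyl-8-[(4aS,8aS)-2,5,5,8a-tetramethyl-3,4,4a,5,6,7,8,8a-octahydronaphthalen-1-yl]octa-3,5-dienoate, via alkylzinc iodide 31 (not isolated)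
Conditions: Zn dust, LiCl, THF, 35 °C; then 20, Pd(OAc)2 (3 mol%), CPhos (6 mol%), THF/toluene, rt to 45 °C
Reagents that add atoms: none
Why: Zinc insertion into the primary iodide gives an ester-tolerant alkylzinc reagent that undergoes Negishi sp3–sp2 cross-coupling with the enol triflate, which attaches the complete side chain to C9 without touching the three stereocentres.

Compound list
1 | isobutyronitrile | CC(C)C#N | starting material
2 | 1,3-diiodopropane | ICCCI | starting material
3 | lithiated isobutyronitrile | [Li+].C[C-](C)C#N | intermediate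
4 | 5-iodo-2,2-dimethylpentanenitrile | N#CC(C)(C)CCCI | intermediate
5 | 2-methylpent-1-en-3-one | CCC(=O)C(C)=C | starting material
6 | lithium 2-methylpenta-1,3-dien-3-olate | [Li+].CC=C([O-])C(C)=C | intermediate
7 | rac-2,2,6,8-tetramethyl-7-oxonon-8-enenitrile | N#CC(C)(C)CCCC(C)C(=O)C(C)=C | intermediate
8 | 7-{[tert-butyl(dimethyl)silyl]oxy}-2,2,6,8-tetramethylnona-6,8-dienenitrile (6E/6Z mixture) | N#CC(C)(C)CCCC(C)=C(O[Si](C)(C)C(C)(C)C)C(C)=C | intermediate
9 | 7-{[tert-butyl(dimethyl)silyl]oxy}-2,2,6,8-tetramethylnona-6,8-dienal (6E/6Z mixture) | O=CC(C)(C)CCCC(C)=C(O[Si](C)(C)C(C)(C)C)C(C)=C | intermediate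
10 | (S)-4-benzyl-1,3-oxazolidin-2-one | O=C1N[C@@H](Cc2ccccc2)CO1 | starting material
11 | 2-(diethoxyphosphoryl)acetic acid | CCOP(=O)(OCC)CC(=O)O | starting material
12 | 2-(diethoxyphosphoryl)acetic pivalic anhydride | CCOP(=O)(OCC)CC(=O)OC(=O)C(C)(C)C | intermediate
13 | (S)-4-benzyl-3-[2-(diethoxyphosphoryl)acetyl]-1,3-oxazolidin-2-one | CCOP(=O)(OCC)CC(=O)N1[C@@H](Cc2ccccc2)COC1=O | intermediate
14 | (S)-4-benzyl-3-[(2E)-9-{[tert-butyl(dimethyl)silyl]oxy}-4,4,8,10-tetramethylundeca-2,8,10-trienoyl]-1,3-oxazolidin-2-one (8E/8Z mixture) | C=C(C)C(O[Si](C)(C)C(C)(C)C)=C(C)CCCC(C)(C)/C=C/C(=O)N1[C@@H](Cc2ccccc2)COC1=O | intermediate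
15 | (S)-4-benzyl-3-{[(1S,4aS,8aS)-4-{[tert-butyl(dimethyl)silyl]oxy}-3,4a,8,8-tetramethyl-1,2,4a,5,6,7,8,8a-octahydronaphthalen-1-yl]carbonyl}-1,3-oxazolidin-2-one | CC(C)(C)[Si](C)(C)OC1=C(C)C[C@H](C(=O)N3[C@@H](Cc4ccccc4)COC3=O)[C@H]2C(C)(C)CCC[C@]12C | intermediate
16 | (S)-4-benzyl-3-{[(1S,4aS,8aS)-3,4a,8,8-tetramethyl-4-oxodecahydronaphthalen-1-yl]carbonyl}-1,3-oxazolidin-2-one (C3 epimers) | O=C1C(C)C[C@H](C(=O)N3[C@@H](Cc4ccccc4)COC3=O)[C@H]2C(C)(C)CCC[C@]12C | intermediate
17 | (1S,4aS,8aS)-3,4a,8,8-tetramethyl-4-oxodecahydronaphthalene-1-carboxylic acid (C3 epimers) | O=C1C(C)C[C@H](C(=O)O)[C@H]2C(C)(C)CCC[C@]12C | intermediate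
18 | (4aS,8aS)-2,5,5,8a-tetramethyloctahydronaphthalen-1(2H)-one (C2 epimers) | O=C1C(C)CC[C@H]2C(C)(C)CCC[C@]12C | intermediate
19 | potassium (4aS,8aS)-2,5,5,8a-tetramethyl-3,4,4a,5,6,7,8,8a-octahydronaphthalen-1-olate | [K+].[O-]C1=C(C)CC[C@H]2C(C)(C)CCC[C@]12C | intermediate
20 | (4aS,8aS)-2,5,5,8a-tetramethyl-3,4,4a,5,6,7,8,8a-octahydronaphthalen-1-yl trifluoromethanesulfonate | O=S(=O)(OC1=C(C)CC[C@H]2C(C)(C)CCC[C@]12C)C(F)(F)F | intermediate
21 | methyl (S)-3-hydroxy-2-methylpropanoate | COC(=O)[C@@H](C)CO | starting material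
22 | methyl (S)-3-{[tert-butyl(dimethyl)silyl]oxy}-2-methylpropanoate | COC(=O)[C@@H](C)CO[Si](C)(C)C(C)(C)C | intermediate
23 | (S)-3-{[tert-butyl(dimethyl)silyl]oxy}-2-methylpropanal | O=C[C@@H](C)CO[Si](C)(C)C(C)(C)C | intermediate
24 | tert-butyl{[(2R,3E)-4-iodo-2-methylbut-3-en-1-yl]oxy}dimethylsilane | I/C=C/[C@@H](C)CO[Si](C)(C)C(C)(C)C | intermediate
25 | (2R,3E)-4-iodo-2-methylbut-3-enoic acid | I/C=C/[C@@H](C)C(=O)O | intermediate
26 | methyl (2R,3E)-4-iodo-2-methylbut-3-enoate | I/C=C/[C@@H](C)C(=O)OC | intermediate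
27 | but-3-yn-1-ol | C#CCCO | starting material
28 | dimethyl{(1E)-4-[(dimethylalumanyl)oxy]-2-methylbut-1-en-1-yl}alumane | C[Al](C)/C=C(\C)CCO[Al](C)C | intermediate
29 | methyl (2R,3E,5E)-8-hydroxy-2,6-dimethylocta-3,5-dienoate | COC(=O)[C@H](C)/C=C/C=C(\C)CCO | intermediate
30 | methyl (2R,3E,5E)-8-iodo-2,6-dimethylocta-3,5-dienoate | COC(=O)[C@H](C)/C=C/C=C(\C)CCI | intermediate
31 | {(3E,5E,7R)-8-methoxy-3,7-dimethyl-8-oxoocta-3,5-dien-1-yl}zinc iodide | COC(=O)[C@H](C)/C=C/C=C(\C)CC[Zn]I | intermediate
32 | methyl (2R,3E,5E)-2,6-dimethyl-8-[(4aS,8aS)-2,5,5,8a-tetramethyl-3,4,4a,5,6,7,8,8a-octahydronaphthalen-1-yl]octa-3,5-dienoate | COC(=O)[C@H](C)/C=C/C=C(\C)CCC1=C(C)CC[C@H]2C(C)(C)CCC[C@]12C | target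

Total step count: 18. Longest linear sequence: 10 steps (steps 1, 2, 3, 4, 6, 7, 8, 9, 10 and 18).

Steps most likely to fail and their fallbacks

Step 7 (key step). The silyl group may be lost before C–C bond formation, or the reaction may run stepwise and stop after the first bond. The trans fusion may also erode, because the enol ether isomer with the tether on the inside cannot reach the endo arrangement. The fallback makes the two bonds in two operations. Starting from 14, TiCl4 in CH2Cl2 at −78 °C should effect only the intramolecular Mukaiyama–Michael addition of C10 to C5 (ring A, same chelate-controlled face). Aqueous work-up should then give (S)-4-benzyl-3-{2-[(1S,2S)-2,6,6-trimethyl-2-(2-methylprop-2-enoyl)cyclohexyl]acetyl}-1,3-oxazolidin-2-one F1. LiN(SiMe3)2 in THF at −78 to 0 °C should then close ring B by 6-endo Michael addition of the imide enolate (C6) to the isopropenyl ketone (C7), and protonation returns the route to 16.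

Step 18. Transmetalation and reductive elimination at the tetrasubstituted enol triflate beside quaternary C10 may be slow, so that β-hydride elimination and protodezincation consume the valuable functionalised zinc reagent. The fallback extends the chain linearly and forms the diene bond last. Starting from 20, Negishi coupling with an excess of the small, robust reagent [4-(trimethylsilyl)but-3-yn-1-yl]zinc bromide F2 (from commercial (4-bromobut-1-yn-1-yl)trimethylsilane, Zn dust and LiCl) should give trimethyl{4-[(4aS,8aS)-2,5,5,8a-tetramethyl-3,4,4a,5,6,7,8,8a-octahydronaphthalen-1-yl]but-1-yn-1-yl}silane F3. K2CO3 in MeOH should give (4aS,8aS)-1-(but-3-yn-1-yl)-2,5,5,8a-tetramethyl-3,4,4a,5,6,7,8,8a-octahydronaphthalene F4. Carboalumination with Me3Al and Cp2ZrCl2 should give the alkenylalane dimethyl{(1E)-2-methyl-4-[(4aS,8aS)-2,5,5,8a-tetramethyl-3,4,4a,5,6,7,8,8a-octahydronaphthalen-1-yl]but-1-en-1-yl}alumane F5, which is coupled in the same flask with 26 (ZnCl2, Pd(PPh3)4, THF) to arrive at 32.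

Step 2. Anionic oligomerisation of the enone (dienolate adding to unreacted isopropenyl ketone) and proton exchange leading to polyalkylation may outrun the slow alkylation by the unactivated iodide. The fallback builds the ketone from an amide. Starting from 4, α-alkylation of commercial N-methoxy-N-methylpropanamide (LiN(iPr)2, THF, −78 °C) should give the N-methoxy-N-methylamide 6-cyano-N-methoxy-N,2,6-trimethylheptanamide F6. Addition of CH2=C(CH3)MgBr (THF, 0 °C) stops at the chelated tetrahedral intermediate and returns the route to 7 on work-up.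

Further compounds
F1 | step 7 | (S)-4-benzyl-3-{2-[(1S,2S)-2,6,6-trimethyl-2-(2-methylprop-2-enoyl)cyclohexyl]acetyl}-1,3-oxazolidin-2-one | C=C(C)C(=O)[C@@]1(C)CCCC(C)(C)[C@@H]1CC(=O)N2[C@@H](Cc3ccccc3)COC2=O
F2 | step 18 | [4-(trimethylsilyl)but-3-yn-1-yl]zinc bromide | C[Si](C)(C)C#CCC[Zn]Br
F3 | step 18 | trimethyl{4-[(4aS,8aS)-2,5,5,8a-tetramethyl-3,4,4a,5,6,7,8,8a-octahydronaphthalen-1-yl]but-1-yn-1-yl}silane | C[Si](C)(C)C#CCCC1=C(C)CC[C@H]2C(C)(C)CCC[C@]12C
F4 | step 18 | (4aS,8aS)-1-(but-3-yn-1-yl)-2,5,5,8a-tetramethyl-3,4,4a,5,6,7,8,8a-octahydronaphthalene | C#CCCC1=C(C)CC[C@H]2C(C)(C)CCC[C@]12C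
F5 | step 18 | dimethyl{(1E)-2-methyl-4-[(4aS,8aS)-2,5,5,8a-tetramethyl-3,4,4a,5,6,7,8,8a-octahydronaphthalen-1-yl]but-1-en-1-yl}alumane | C[Al](C)/C=C(\C)CCC1=C(C)CC[C@H]2C(C)(C)CCC[C@]12C
F6 | step 2 | 6-cyano-N-methoxy-N,2,6-trimethylheptanamide | CON(C)C(=O)C(C)CCCC(C)(C)C#N
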